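(The numbers in the tables were computed for substances that don't exist.)

Q in the flask at 30 min, and the change that raises it most, were what I had to forecast.

| setting | north-east | west | south | flask |
|---|---|---|---|---|
| L | 0.13 M | 0.20 M | 0.091 M | 0.091 M |
| G | 1.8 equiv | 1.8 equiv | 0.90 equiv | 1.80 equiv |
| remark | run made earlier | run made earlier | run made earlier |  |
| time |  |  |  | 30 min |

| run | time / min | Q / % |
|---|---|---|
| north-east | 1.33 | 1 |
| north-east | 2.00 | 1 |
| north-east | 3.00 | 0 |
| north-east | 5.00 | 6 |
| north-east | 8.00 | 7 |
| north-east | 12.0 | 11 |
| north-east | 20.0 | 17 |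
| west | 1.00 | 1 |
| west | 3.00 | 2 |
| west | 5.00 | 3 |
| west | 8.00 | 5 |
| west | 10.0 | 8 |
| west | 15.0 | 15 |
| west | 20.0 | 16 |
| south | 1.33 | 0 |
| south | 2.50 | 1 |
| south | 5.00 | 1 |
| south | 10.0 | 3 |
| south | 20.0 | 8 |

(each reading ± 1.5 percentage points)

1. Q at 30 min, in percent of the L charged
2. the change that raises the amount of Q at 30 min, in percent of the L charged most ("none" if none brings more than 2 percentage points) (birch / larch / ash / none)
3. amount of Q at 30 min, in percent of the L charged, after birch

- birch: doubling the solubility of L, all else as stated
- larch: doubling the amount of G, all else as stated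
- ash: doubling the dissolution coefficient of L, all else as stated

- in percentages every species weighs as the L in it: one Z counts as two
- as a solid, counted per litre of solution: L
- on the list of suspects stand: Q <-> J; L + Q -> Z; L <-> X; X + G -> Q
- at the start none of L is in solution

I asked first which numbers mattered. The north-east and west runs, at 0.13 M and 0.20 M of L with the same equivalents of G, read 17% and 16% at 20.0 min, so I let [L] go. The south run, with half the equivalents, read about half the Q, so the equivalents counted in full. Time counted too, since the west run went from 8% at 10.0 min to 16% at 20.0 min. The number to know well was therefore the rate itself: a scatter of 1.5 percentage points on 17% is 8.82% of that reading.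

So I counted turnovers: the share of the charged G that has become Q, which is Q in percent of L divided by the equivalents. At 20.0 min the runs gave 9.44%, 8.89% and 8.89%, like a pseudo-first-order turnover of G. Their mean, carried in proportion to 30 min, made the turnover count 13.6%. Times 1.80 equiv, that gave me 24.5% of Q.

The forecast said 23%, just below mine, with birch best at 42%, and added: “this is a close call; I lean birch”.

The flask gave 24.4%. The best change was larch, worth 21 points against 12 points for birch, which reached 36.7%.

    Q ⇌ J (K = 4.60, k = 4.34 × 10⁻⁴ s⁻¹)
    L + Q → Z (k = 6.12 × 10⁻⁴ L mol⁻¹ s⁻¹)
    L ⇌ X, rate k3*(cs3 - [X]) while solid is left; crystals form when [X] > cs3 (solubility = 41.0 mM, k = 0.00490 s⁻¹)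
    X + G → Q (k = 0.00354 L mol⁻¹ s⁻¹)

Part of the Q missing from the flask traces to the low solubility of X and to Q turning into J: without the solubility limit Q stood at 37.6%, without the J step at 33.8%. For a further flask, like this one but with 4.50 equiv of G, my count gave 61.2%, more than the 53.0% of Q that flask reached. That flask had spent G for 74.7% of L, and J held 21.2%.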